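Its constants were set for the occasion; no experiment stands behind them.

The constants describe E leaving by two first-order exits, E → Q and E → L, while E also binds G in a fast balance; I had three flasks that differed in run time.

    Q → G (k1 = 0.43 s⁻¹)
    E → L (k2 = 0.10 s⁻¹)
    E + G ⇌ E.G, settled at all times (K3 = 190 L mol⁻¹)
    L → D (k4 = 0.028 s⁻¹)
    E → Q (k5 = 0.086 s⁻¹)

| setting | ash | elm | larch |
|---|---|---|---|
| E | 0.013 M | 0.013 M | 0.013 M |
| time | 3.0 min | 6.0 min | 12 min |

- percentages count the E that a species holds: one E.G counts as two
- G is meant together with its E.G
- in an amount of G, one E.G counts as one G
- run time (ash): 3.0 min

- which of the two there is more of at the end, ash (G / D)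
- which of the two there is more of at the end, elm (G / D)
- which of the two there is more of at the end, larch (G / D)
- how much G is there at the end, in percent of the E charged: ash
- how much G is there at the end, in percent of the E charged: elm
- how much G is there at the end, in percent of the E charged: larch

Two numbers did not seem to go together. The binding constant times the starting [E] is 2.5 in ash, so binding is no small correction, yet the rates of the two exits contain no binding constant.

I replaced the curve of free [E] by its mean over the run. The turnover of E → Q was then 0.086 s⁻¹ times mean [E] times the time, and that of E → L was 0.10 s⁻¹ times the same mean and the same time. Mean and time cancelled in the ratio, so the replacement made no error there, however the curve bent. The share came to 46.2%: the rate constant of E → Q over the sum of the constants of both exits. I called this the branching share, the usual term being selectivity.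

Binding could still delay the end. With G at that share of the charge, I estimated that the pool of E, free and bound, would decay slower by a factor of 2.14, which gave an estimated lifetime of 0.192 min. That is shorter than the 3.0 min of ash, the shortest run. L has a half-life of 0.413 min, also shorter than that run. So I expected G at 46.2% in ash, elm and larch, with D ahead, since the route through L takes 53.8% of E.

The forecast gave G at 46.2% for ash, elm and larch alike, within 45.7% to 46.7%, and D as the larger, holding that “Binding to G only buffers E”.

The simulation gave G at 46.2% in ash, 46.2% in elm and 46.2% in larch, and D at 53.3%, 53.8% and 53.8%, so D was the larger in each, as forecast.

G stood at the branching share 46.2% in ash, elm and larch, and a reading ten times later left it unchanged in ash and in larch. In larch, half the turnover of E → Q was done by 0.0656 min and half that of L → D by 0.540 min, which is later but still well inside the run of 12 min. For a further flask like larch but with 0.0078 M of E, the share contains no [E], so it again gave 46.2%; the simulation gave 46.2%.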